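**Retrosynthetic overview**

1. The strategy rests on C3 of ring B. C3 carries OH, CH2OH and the benzylic C4H2, so CH2OH and C4 are the two arms of a 3-substituted oxetan-3-ol. C4 is bonded to C4a, the ring A carbon para to the C7 oxygen, so ring B is closed last through C4–C4a (18 ⇐ 17 ⇐ 16 ⇐ 15).
2. 15 ⇐ dioxolanone 12 + oxetan-3-one 13 by aldol addition. C1 bears H and two almost identical aryl groups and cannot bias C2, so C2 is fixed from the acetal carbon of a tert-butyl dioxolanone.
3. 12 ⇐ hydroxy acid 11 ⇐ diol 10 ⇐ epoxy alcohol 6 + aryl Grignard reagent 9. Asymmetric epoxidation sets C2, and invertive aryl transfer to the benzylic epoxide carbon sets C1.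
4. 6 ⇐ 3,4,5-trihydroxybenzaldehyde 1 by benzylation, Wittig olefination and reduction. Ring order: both arenes are bought, the temporary dioxolanone is formed in step 8, the oxetane is brought in intact in step 9, and ring B is closed in step 10.

Key step: step 10

Assumption: C1–C4, C4a and C8a are numbered as in the tetralin of the target throughout, and compounds 1, 3, 7 and 13 are taken as commercial.

**Route**

Step 1
Reactants: 1 3,4,5-trihydroxybenzaldehyde
Product: 2 3,4,5-tris(benzyloxy)benzaldehyde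
Conditions: BnBr (3.3 equiv), K2CO3, DMF, 60 °C, N2
Reagents that add atoms: benzyl bromide, BrCc1ccccc1
Why: Williamson ether synthesis on the three phenols under exclusion of air should give the tribenzyl ether while the aldehyde is untouched.

Step 2
Reactants: 2 3,4,5-tris(benzyloxy)benzaldehyde; 3 (ethoxycarbonylmethylene)triphenylphosphorane
Product: 4 ethyl (E)-3-[3,4,5-tris(benzyloxy)phenyl]prop-2-enoate
Conditions: toluene, 90 °C
Reagents that add atoms: none
Why: Wittig olefination of an aromatic aldehyde by a stabilised ylide should give the (E)-enoate, which brings in C2 and the carboxyl carbon.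

Step 3
Reactants: 4 ethyl (E)-3-[3,4,5-tris(benzyloxy)phenyl]prop-2-enoate
Product: 5 (E)-3-[3,4,5-tris(benzyloxy)phenyl]prop-2-en-1-ol
Conditions: iBu2AlH (2.5 equiv), CH2Cl2, −78 °C; Rochelle salt
Reagents that add atoms: none
Why: 1,2-reduction of the conjugated ester by the aluminium hydride at low temperature should give the allylic alcohol without touching the alkene or the benzyl ethers.

Step 4
Reactants: 5 (E)-3-[3,4,5-tris(benzyloxy)phenyl]prop-2-en-1-ol
Product: 6 [(2S,3S)-3-[3,4,5-tris(benzyloxy)phenyl]oxiran-2-yl]methanol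
Conditions: Ti(OiPr)4 (10 mol%), L-(+)-diisopropyl tartrate (12 mol%), tBuOOH, 4 Å MS, CH2Cl2, −20 °C
Reagents that add atoms: tert-butyl hydroperoxide, CC(C)(C)OO
Why: Sharpless asymmetric epoxidation with the L-(+)-tartrate should deliver oxygen to the face of the (E)-allylic alcohol that gives the (2S,3S)-epoxide, which fixes C2 and the benzylic centre that becomes C1; the 4-benzyloxy group is twisted by its two neighbours and donates poorly, so the benzylic C–O bond should survive the catalytic conditions.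

Step 5
Reactants: 7 5-bromo-2-methoxyphenol
Product: 8 2-(benzyloxy)-4-bromo-1-methoxybenzene
Conditions: BnBr, K2CO3, acetone, reflux
Reagents that add atoms: benzyl bromide, BrCc1ccccc1
Why: Williamson ether synthesis should protect the phenol, leaving bromine para to the methoxy group, which is where C1 must attach to ring A.

Step 6
Reactants: 6 [(2S,3S)-3-[3,4,5-tris(benzyloxy)phenyl]oxiran-2-yl]methanol; 8 2-(benzyloxy)-4-bromo-1-methoxybenzene
Product: 10 (2R,3R)-3-[3-(benzyloxy)-4-methoxyphenyl]-3-[3,4,5-tris(benzyloxy)phenyl]propane-1,2-diol, via arylmagnesium bromide 9 (not isolated)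
Conditions: 8, Mg, cat. I2, THF, 40 °C; then 6 (0.33 equiv), CuI (10 mol%), THF, −30 to 0 °C; aq. NH4Cl
Reagents that add atoms: none
Why: Copper-catalysed SN2 opening of a 2,3-epoxy alcohol by an aryl Grignard reagent should take place at the benzylic carbon with inversion, so the (3S)-epoxide carbon becomes the (R)-diarylmethine that is C1, while the carbinol carbon that becomes C2 is untouched.

Step 7
Reactants: 10 (2R,3R)-3-[3-(benzyloxy)-4-methoxyphenyl]-3-[3,4,5-tris(benzyloxy)phenyl]propane-1,2-diol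
Product: 11 (2R,3R)-3-[3-(benzyloxy)-4-methoxyphenyl]-2-hydroxy-3-[3,4,5-tris(benzyloxy)phenyl]propanoic acid
Conditions: TEMPO (10 mol%), NaClO2 (2 equiv), NaOCl (5 mol%), MeCN/phosphate buffer pH 6.8, 35 °C; then pH 3
Reagents that add atoms: sodium chlorite, [Na+].[O-]Cl=O
Why: Oxoammonium-catalysed oxidation with chlorite as the terminal oxidant should convert only the primary alcohol, through the aldehyde, into the acid and spare the secondary hydroxyl and both stereocentres, the merely catalytic hypochlorite keeping the electron-rich rings from chlorination.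

Step 8
Reactants: 11 (2R,3R)-3-[3-(benzyloxy)-4-methoxyphenyl]-2-hydroxy-3-[3,4,5-tris(benzyloxy)phenyl]propanoic acid
Product: 12 (2R,5R)-5-{(R)-[3-(benzyloxy)-4-methoxyphenyl][3,4,5-tris(benzyloxy)phenyl]methyl}-2-tert-butyl-1,3-dioxolan-4-one
Conditions: tBuCHO (3 equiv), TsOH·H2O (10 mol%), CH2Cl2, reflux over 4 Å MS; minor trans isomer removed by crystallisation or chromatography
Reagents that add atoms: pivalaldehyde, CC(C)(C)C=O
Why: Acid-catalysed acetalisation of an α-hydroxy acid with pivalaldehyde should favour the 2,5-cis dioxolanone under equilibrating conditions, so the (R) configuration of C2 is copied onto the acetal carbon as (R).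

Step 9
Reactants: 12 (2R,5R)-5-{(R)-[3-(benzyloxy)-4-methoxyphenyl][3,4,5-tris(benzyloxy)phenyl]methyl}-2-tert-butyl-1,3-dioxolan-4-one; 13 oxetan-3-one
Product: 15 (2R,5S)-5-{(R)-[3-(benzyloxy)-4-methoxyphenyl][3,4,5-tris(benzyloxy)phenyl]methyl}-2-tert-butyl-5-(3-hydroxyoxetan-3-yl)-1,3-dioxolan-4-one, via lithium enolate 14 (not isolated)
Conditions: LiN(iPr)2 (commercial solution, 1.1 equiv), THF, −78 °C; then 13 (1.5 equiv), −78 °C; AcOH, −78 °C
Reagents that add atoms: none
Why: Aldol addition of a chiral dioxolanone enolate (self-regeneration of stereocentres) should take the ketone on the face anti to the tert-butyl group, so the new C2–C3 bond replaces the former C2–H with retention and the quaternary C2 is set by the acetal carbon and not by C1; the strained ketone is highly electrophilic and its aldolate should be slow to revert.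

Step 10
Reactants: 15 (2R,5S)-5-{(R)-[3-(benzyloxy)-4-methoxyphenyl][3,4,5-tris(benzyloxy)phenyl]methyl}-2-tert-butyl-5-(3-hydroxyoxetan-3-yl)-1,3-dioxolan-4-one
Product: 16 spiro-dioxolanone tetralin, (1S,2S,3R) in tetralin numbering with (R) acetal carbon: 7-(benzyloxy)-3-hydroxy-3-(hydroxymethyl)-6-methoxy-1-[3,4,5-tris(benzyloxy)phenyl]tetralin whose C2 is C5 of the 2-tert-butyl-1,3-dioxolan-4-one
Conditions: Sc(OTf)3 (10 mol%), MeNO2/CH2Cl2, 0 °C to rt, 5 mM
Reagents that add atoms: none
Why: Sc(OTf)3 binds the oxetane oxygen, the ring A carbon para to the benzyloxy group attacks one CH2 from the backside, and the arenium ion loses a proton, so the oxygen stays on the other arm as CH2OH and the reaction is driven by release of ring strain. The closest known reaction type is the Lewis-acid Friedel–Crafts alkylation of arenes by oxetanes, together with the epoxy-arene cyclisation; ring B closes in a 6-exo-tet mode by forming C4–C4a. Backside attack forces the untouched arm anti-periplanar to the forming C4–C4a bond, so it sits equatorial on the nascent ring with the C3 hydroxyl axial, and the two arms therefore correspond to the two half-chairs. The half-chair reached through the arm that gives (3R) has the C2 oxygen axial and trans to the C3 hydroxyl, the lactone carbonyl equatorial and the C1 aryl pseudo-equatorial, whereas the other needs carbonyl and aryl axial with the aryl syn-diaxial to the C3 hydroxyl, so C1 and C2 should control the new centre C3. The step also needs ring A to react in preference to the pendant ring, and at the position para rather than ortho to its benzyloxy group: the pendant ring could bond only through a carbon flanked by a benzyloxy group and would push the other aryl axial, and the other ortho carbon of ring A lies between two substituents. The acylal ring keeps the C2 oxygen and the carboxyl group masked, so neither can open the oxetane in place of the arene.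

Step 11
Reactants: 16 spiro-dioxolanone tetralin
Product: 17 (1S,2S,3R)-7-(benzyloxy)-2,3-dihydroxy-3-(hydroxymethyl)-6-methoxy-1-[3,4,5-tris(benzyloxy)phenyl]-1,2,3,4-tetrahydronaphthalene-2-carboxylic acid
Conditions: LiOH·H2O (5 equiv), THF/MeOH/H2O, rt to 40 °C; then 1 M HCl to pH 3 at 0 °C
Reagents that add atoms: lithium hydroxide, [Li+].[OH-]
Why: Saponification of the acylal lactone should release the carboxylate and pivalaldehyde by collapse of the hemiacetal, any γ-lactone formed by acyl transfer to the CH2OH group is hydrolysed to the same carboxylate, no centre is epimerisable, and the benzyl ethers keep the phenols safe from base and air.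

Step 12
Reactants: 17 (1S,2S,3R)-7-(benzyloxy)-2,3-dihydroxy-3-(hydroxymethyl)-6-methoxy-1-[3,4,5-tris(benzyloxy)phenyl]-1,2,3,4-tetrahydronaphthalene-2-carboxylic acid
Product: 18 (1S,2S,3R)-2,3,7-trihydroxy-3-(hydroxymethyl)-6-methoxy-1-(3,4,5-trihydroxyphenyl)-1,2,3,4-tetrahydronaphthalene-2-carboxylic acid (CNP0174537.1)
Conditions: H2 (1 atm), Pd/C (10%), THF/MeOH, rt; filtration under argon, no heating
Reagents that add atoms: none
Why: Hydrogenolysis of the four benzyl ethers over Pd/C under neutral conditions should free the phenols without touching the diarylmethine C1–H, the tertiary alcohols or the acid, and should leave the γ-hydroxy acid unlactonised.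

**Compound list**

1 | 3,4,5-trihydroxybenzaldehyde | O=Cc1cc(O)c(O)c(O)c1 | starting material
2 | 3,4,5-tris(benzyloxy)benzaldehyde | O=Cc1cc(OCc2ccccc2)c(OCc2ccccc2)c(OCc2ccccc2)c1 | intermediate
3 | (ethoxycarbonylmethylene)triphenylphosphorane | CCOC(=O)C=P(c1ccccc1)(c1ccccc1)c1ccccc1 | starting material
4 | ethyl (E)-3-[3,4,5-tris(benzyloxy)phenyl]prop-2-enoate | CCOC(=O)/C=C/c1cc(OCc2ccccc2)c(OCc2ccccc2)c(OCc2ccccc2)c1 | intermediate
5 | (E)-3-[3,4,5-tris(benzyloxy)phenyl]prop-2-en-1-ol | OC/C=C/c1cc(OCc2ccccc2)c(OCc2ccccc2)c(OCc2ccccc2)c1 | intermediate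
6 | [(2S,3S)-3-[3,4,5-tris(benzyloxy)phenyl]oxiran-2-yl]methanol | OC[C@@H]1O[C@H]1c1cc(OCc2ccccc2)c(OCc2ccccc2)c(OCc2ccccc2)c1 | intermediate
7 | 5-bromo-2-methoxyphenol | COc1ccc(Br)cc1O | starting material
8 | 2-(benzyloxy)-4-bromo-1-methoxybenzene | COc1ccc(Br)cc1OCc1ccccc1 | intermediate
9 | [3-(benzyloxy)-4-methoxyphenyl]magnesium bromide | COc1ccc([Mg]Br)cc1OCc1ccccc1 | intermediate
10 | (2R,3R)-3-[3-(benzyloxy)-4-methoxyphenyl]-3-[3,4,5-tris(benzyloxy)phenyl]propane-1,2-diol | COc1ccc(cc1OCc1ccccc1)[C@H](c1cc(OCc2ccccc2)c(OCc2ccccc2)c(OCc2ccccc2)c1)[C@@H](O)CO | intermediate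
11 | (2R,3R)-3-[3-(benzyloxy)-4-methoxyphenyl]-2-hydroxy-3-[3,4,5-tris(benzyloxy)phenyl]propanoic acid | COc1ccc(cc1OCc1ccccc1)[C@H](c1cc(OCc2ccccc2)c(OCc2ccccc2)c(OCc2ccccc2)c1)[C@@H](O)C(=O)O | intermediate
12 | (2R,5R)-5-{(R)-[3-(benzyloxy)-4-methoxyphenyl][3,4,5-tris(benzyloxy)phenyl]methyl}-2-tert-butyl-1,3-dioxolan-4-one | COc1ccc(cc1OCc1ccccc1)[C@H](c1cc(OCc2ccccc2)c(OCc2ccccc2)c(OCc2ccccc2)c1)[C@@H](O3)C(=O)O[C@@H]3C(C)(C)C | intermediate
13 | oxetan-3-one | O=C1COC1 | starting material
14 | lithium enolate of 12: lithium (2R)-5-{(R)-[3-(benzyloxy)-4-methoxyphenyl][3,4,5-tris(benzyloxy)phenyl]methyl}-2-tert-butyl-1,3-dioxol-4-olate | COc1ccc(cc1OCc1ccccc1)[C@H](c1cc(OCc2ccccc2)c(OCc2ccccc2)c(OCc2ccccc2)c1)C3=C([O-])O[C@H](C(C)(C)C)O3.[Li+] | intermediate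
15 | (2R,5S)-5-{(R)-[3-(benzyloxy)-4-methoxyphenyl][3,4,5-tris(benzyloxy)phenyl]methyl}-2-tert-butyl-5-(3-hydroxyoxetan-3-yl)-1,3-dioxolan-4-one | COc1ccc(cc1OCc1ccccc1)[C@H](c1cc(OCc2ccccc2)c(OCc2ccccc2)c(OCc2ccccc2)c1)[C@@](O3)(C(=O)O[C@@H]3C(C)(C)C)C1(O)COC1 | intermediate
16 | spiro-dioxolanone tetralin: (2R,4S,1'S,3'R)-7'-(benzyloxy)-2-tert-butyl-3'-hydroxy-3'-(hydroxymethyl)-6'-methoxy-1'-[3,4,5-tris(benzyloxy)phenyl]-3',4'-dihydro-1'H-spiro[1,3-dioxolane-4,2'-naphthalen]-5-one | COc1cc2c(cc1OCc1ccccc1)[C@H](c1cc(OCc3ccccc3)c(OCc3ccccc3)c(OCc3ccccc3)c1)[C@@](O4)(C(=O)O[C@@H]4C(C)(C)C)[C@](O)(CO)C2 | intermediate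
17 | (1S,2S,3R)-7-(benzyloxy)-2,3-dihydroxy-3-(hydroxymethyl)-6-methoxy-1-[3,4,5-tris(benzyloxy)phenyl]-1,2,3,4-tetrahydronaphthalene-2-carboxylic acid | COc1cc2c(cc1OCc1ccccc1)[C@H](c1cc(OCc3ccccc3)c(OCc3ccccc3)c(OCc3ccccc3)c1)[C@@](O)(C(=O)O)[C@](O)(CO)C2 | intermediate
18 | (1S,2S,3R)-2,3,7-trihydroxy-3-(hydroxymethyl)-6-methoxy-1-(3,4,5-trihydroxyphenyl)-1,2,3,4-tetrahydronaphthalene-2-carboxylic acid | COc1cc2c(cc1O)[C@H](c1cc(O)c(O)c(O)c1)[C@@](O)(C(=O)O)[C@](O)(CO)C2 | target

**Step count and risks**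

Total step count: 12. Longest linear sequence: 11 steps (steps 1–4 and 6–12); step 5 is a one-step side branch.

Steps most likely to fail:

1. Step 10. The arene may attack the other oxetane arm, giving poor selection between the diastereotopic CH2 groups, for example because peri strain between the pseudo-equatorial C1 aryl and C8–H offsets the preferred half-chair. The fallback sets out from 15 and comes back at 16; it fixes C3 by osmylation of an exocyclic alkene instead of by arm selection. The cyclisation is run as before and the C3 epimer of 16, the (3S)-diol F1, is separated. 1,1'-Thiocarbonyldiimidazole (DMAP, toluene, 80 °C) should convert its tertiary/primary 1,2-diol into the cyclic thiocarbonate F2. Corey–Winter olefination (P(OMe)3, 110 °C) should give the 3-methylene tetralin F3. Dihydroxylation (OsO4 cat., N-methylmorpholine N-oxide, acetone/H2O) should then occur anti to the axial allylic C2 oxygen, as is usual for osmylation of allylic ethers, placing the new C3 hydroxyl trans to it and returning 16.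

2. Step 9. Addition of the fully substituted, hindered enolate may stay incomplete, or the aldolate may revert on warming. The fallback sets out from 12 and comes back at 15. Enolate 14 is trapped with Me3SiCl at −78 °C as the silyl ketene acetal F4. A fluoride-catalysed Mukaiyama aldol addition to 13 (Bu4N[Ph3SiF2] 10 mol%, THF, −40 °C), still anti to the tert-butyl group, should give the trimethylsilyl ether F5, in which the tertiary oxygen is silylated as it forms and cannot revert. HF·pyridine (THF, 0 °C) then frees 15.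

3. Step 6. The aryl group may be delivered to C2 instead of the benzylic carbon, or the benzylic C–O bond may ionise before substitution, which would erode the configuration of C1. The fallback sets out from ester 4 and comes back at 11; C1 is then set by catalyst control and C2 by an auxiliary.
   - Hayashi–Miyaura 1,4-addition of bought [3-(benzyloxy)-4-methoxyphenyl]boronic acid (COc1ccc(B(O)O)cc1OCc1ccccc1) to 4 with [RhCl(C2H4)2]2 and a chiral 2,5-diphenylbicyclo[2.2.2]octa-2,5-diene (KOH, dioxane/H2O, 50 °C) should give the (3R)-diaryl ester F6. The sense of induction of this ligand on this substrate has not been derived here; the ligand antipode that gives the (3R)-ester is to be used.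
   - LiOH (THF/H2O) should give the acid F7.
   - Coupling with (R)-4-benzyloxazolidin-2-one (PivCl, Et3N, LiCl, THF) should give the imide F8.
   - Enolate hydroxylation under control of the Evans auxiliary (NaN(SiMe3)2, THF, −78 °C, then 2-(phenylsulfonyl)-3-phenyloxaziridine) should attack the chelated Z-enolate anti to the benzyl group, independently of C1, and give the (2R)-hydroxy imide F9.
   - LiOH/H2O2 (THF/H2O, 0 °C) should release 11.

**Further compounds**

F1 | step 10 | C3 epimer of 16: (2R,4S,1'S,3'S)-7'-(benzyloxy)-2-tert-butyl-3'-hydroxy-3'-(hydroxymethyl)-6'-methoxy-1'-[3,4,5-tris(benzyloxy)phenyl]-3',4'-dihydro-1'H-spiro[1,3-dioxolane-4,2'-naphthalen]-5-one | COc1cc2c(cc1OCc1ccccc1)[C@H](c1cc(OCc3ccccc3)c(OCc3ccccc3)c(OCc3ccccc3)c1)[C@@](O4)(C(=O)O[C@@H]4C(C)(C)C)[C@@](O)(CO)C2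
F2 | step 10 | cyclic thiocarbonate of F1 (1,3-dioxolane-2-thione spiro-fused at C3 through the C3 oxygen and the CH2O arm) | COc1cc2c(cc1OCc1ccccc1)[C@H](c1cc(OCc3ccccc3)c(OCc3ccccc3)c(OCc3ccccc3)c1)[C@@](O4)(C(=O)O[C@@H]4C(C)(C)C)[C@@](O5)(COC5=S)C2
F3 | step 10 | 3-methylene tetralin: (2R,4S,1'S)-7'-(benzyloxy)-2-tert-butyl-6'-methoxy-3'-methylidene-1'-[3,4,5-tris(benzyloxy)phenyl]-3',4'-dihydro-1'H-spiro[1,3-dioxolane-4,2'-naphthalen]-5-one | COc1cc2c(cc1OCc1ccccc1)[C@H](c1cc(OCc3ccccc3)c(OCc3ccccc3)c(OCc3ccccc3)c1)[C@@](O4)(C(=O)O[C@@H]4C(C)(C)C)C(=C)C2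
F4 | step 9 | silyl ketene acetal of 12: (2R)-5-{(R)-[3-(benzyloxy)-4-methoxyphenyl][3,4,5-tris(benzyloxy)phenyl]methyl}-2-tert-butyl-4-(trimethylsilyloxy)-1,3-dioxole | COc1ccc(cc1OCc1ccccc1)[C@H](c1cc(OCc2ccccc2)c(OCc2ccccc2)c(OCc2ccccc2)c1)C3=C(O[Si](C)(C)C)O[C@H](C(C)(C)C)O3
F5 | step 9 | trimethylsilyl ether of 15 at the oxetane hydroxyl | COc1ccc(cc1OCc1ccccc1)[C@H](c1cc(OCc2ccccc2)c(OCc2ccccc2)c(OCc2ccccc2)c1)[C@@](O3)(C(=O)O[C@@H]3C(C)(C)C)C1(O[Si](C)(C)C)COC1
F6 | step 6 | ethyl (3R)-3-[3-(benzyloxy)-4-methoxyphenyl]-3-[3,4,5-tris(benzyloxy)phenyl]propanoate | COc1ccc(cc1OCc1ccccc1)[C@H](c1cc(OCc2ccccc2)c(OCc2ccccc2)c(OCc2ccccc2)c1)CC(=O)OCC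
F7 | step 6 | (3R)-3-[3-(benzyloxy)-4-methoxyphenyl]-3-[3,4,5-tris(benzyloxy)phenyl]propanoic acid | COc1ccc(cc1OCc1ccccc1)[C@H](c1cc(OCc2ccccc2)c(OCc2ccccc2)c(OCc2ccccc2)c1)CC(=O)O
F8 | step 6 | (4R)-4-benzyl-3-{(3R)-3-[3-(benzyloxy)-4-methoxyphenyl]-3-[3,4,5-tris(benzyloxy)phenyl]propanoyl}oxazolidin-2-one | COc1ccc(cc1OCc1ccccc1)[C@H](c1cc(OCc2ccccc2)c(OCc2ccccc2)c(OCc2ccccc2)c1)CC(=O)N1C(=O)OC[C@H]1Cc1ccccc1
F9 | step 6 | (4R)-4-benzyl-3-{(2R,3R)-3-[3-(benzyloxy)-4-methoxyphenyl]-2-hydroxy-3-[3,4,5-tris(benzyloxy)phenyl]propanoyl}oxazolidin-2-one | COc1ccc(cc1OCc1ccccc1)[C@H](c1cc(OCc2ccccc2)c(OCc2ccccc2)c(OCc2ccccc2)c1)[C@@H](O)C(=O)N1C(=O)OC[C@H]1Cc1ccccc1
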